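How much of the racemate the flask turns into product by 15 min, with what excess, and whether the exchange between the two substrates keeps up: these are the questions.

* left-handed product and right-handed product together, in percent of the left-handed substrate and right-handed substrate charged together, at 15 min
* excess of left-handed product over right-handed product in the product at 15 min
* whether the exchange between left-handed substrate and right-handed substrate keeps pace with the reaction: how far the product's excess at 15 min gets from its value without exchange to its value with instant exchange (above 80% keeps pace, below 20% hardly takes part, else lags behind)

| flask | left-handed substrate | right-handed substrate | partner | racemization catalyst | remark | time |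
|---|---|---|---|---|---|---|
| theta | 0.10 M | 0.10 M | 2.7 equiv (fed, over 2.5 min) | 2.5 mol% | run made earlier; the fed solution adds 0.10 times the starting volume |  |
| eta | 0.10 M | 0.10 M | 6 equiv (fed, over 2.5 min) | 2.5 mol% | run made earlier; the fed solution adds 0.10 times the starting volume |  |
| gamma | 0.050 M | 0.050 M | 4 equiv (fed, over 2.5 min) | 2.5 mol% | run made earlier; the fed solution adds 0.10 times the starting volume |  |
| flask | 0.10 M | 0.10 M | 4.00 equiv (fed, over 2.5 min) | 2.5 mol% | the fed solution adds 0.10 times the starting volume | 15 min |

| run | time / min | left-handed product / % | right-handed product / % |
|---|---|---|---|
| theta | 1.33 | 1 | 2 |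
| theta | 4.00 | 7 | 5 |
| theta | 8.00 | 15 | 6 |
| theta | 10.0 | 18 | 8 |
| theta | 15.0 | 22 | 13 |
| eta | 1.33 | 2 | 0 |
| eta | 2.50 | 7 | 5 |
| eta | 4.00 | 13 | 10 |
| eta | 8.00 | 24 | 18 |
| eta | 15.0 | 35 | 21 |
| gamma | 1.33 | 2 | 0 |
| gamma | 2.50 | 2 | 3 |
| gamma | 4.00 | 6 | 3 |
| gamma | 8.00 | 9 | 6 |
| gamma | 15.0 | 17 | 12 |

(standard deviation of a reading: 1.5 percentage points)

- partner is single-handed; left-handed substrate and right-handed substrate are mirror images of each other, charged as a racemate, each of them at the stated concentration
- charges are per starting volume, the dose included; the dosed solution carries all of it
- an excess is the difference of the two amounts in percent of their sum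
- an excess is below zero if the other one leads
- the handed part of partner does not stay in what it makes, so the products of the two hands are mirror images too

The simulated run that looks nearest to the flask is gamma, with the same 4 equiv of partner, but with 0.050 M of each substrate against 0.10 M, so that [partner] as charged is 0.200 M in gamma against 0.400 M in the flask. Counted as the fraction left and not the fraction made, the two substrates together stand at 71.0% in gamma at 15.0 min, 65.0% in theta and 44.0% in eta. Minus the natural logarithm of that fraction, divided by the charged [partner], comes to 1.71 /M, 1.60 /M and 1.37 /M, and the mean 1.56 /M is the exposure per molar of partner. Gamma, at half the substrate, stays in line with the others.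

Gamma therefore ends at 29.0% made because its substrate meets half the [partner] of the flask, although the equivalents agree. This reckoning gives the flask an exponent of 0.623, hence 46.4% made. For the excess it stays with the readings at 15.0 min, 25.7% in theta and 25.0% in eta, and the exposure says nothing about the exchange. The forecast gave 45%, an excess of 25% and an exchange that lags behind, adding: “The data barely separate these limits”.

The flask gives 45.6% with an excess of 23.3%, and the exchange keeps pace, getting 91% of the way, with an excess of right-handed substrate of 0.404% among what is left at 15.0 min.

    partner + left-handed substrate → left-handed product (k = 0.260 /M/min)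
    partner + right-handed substrate → right-handed product (k = 0.160 /M/min)
    left-handed substrate + racemization catalyst ⇌ right-handed substrate + racemization catalyst, rate k3*[racemization catalyst]*[left-handed substrate] forward; the back reaction follows from the equilibrium constant (k = 400 /M/min)
    partner → decomposed reagent (k = 0.0160 /min)
    partner ⇌ dormant form (K = 0.570, k = 0.0820 /min)
    partner → decomposition product (k = 5.60 × 10⁻⁵ /min)

Taken back through the exposure, this result gives 1.52 /M against the 1.56 /M from the runs. The same flask with 10.0 equiv of partner has 1.00 M charged, so 1.56 /M leaves 21.0% of the substrates and makes 79.0%, and that neighbour stands at 79.5%.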